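Feature: in ring B the sp2 carbon C8 carries the exocyclic methylene C17 and is bonded to the stereocentre C9. C8–C9 is therefore an sp2–sp3 bond that can be made from a 2-bromoallyl unit (C7, C8, C17) and a C9 radical released from a carboxyl group on C9.
Cuts (labdane numbering): the acetate; C14=C15 and C12=C13 (two Wittig reactions); C8–C9 (ring B); C6–C7 (2-bromoallyl onto a C6 aldehyde); C9–C10 (tertiary radical onto a fumarate); C1=C10 (metathesis, ring A); C3–C4, C4–C19 and C5–C10 (two enolate alkylations and a conjugate addition on a butenolide that supplies C18, C4, C5 and C6).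
Forward: chiral butenolide acetal, then trisubstituted lactone, ring A by ring-closing metathesis, quaternary C10 with the C9/C11/C12 succinate arm, lactone opened to the C18 ester and C6 aldehyde, bromoallyl arm, ring B by the key step, C12 aldehyde, diene side chain, acetate.
Stereochemistry: (+)-menthol fixes the acetal carbon, which directs the anti conjugate addition (C5). C5 directs the anti alkylation (C4), and the axial C19 methyl of the rigid trans-fused bicycle directs the radical addition (C10). Felkin–Anh addition sets C6, the chair-like closure sets C9, and the stabilised ylide sets 12E.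

Key step: step 13

Remark: labdane numbering is used for all intermediates (C18 = ester carbon on C4, C19 = methyl on C4, C20 = methyl on C10). In the lactones the carbonyl is C18, the alpha carbon C4, the beta carbon C5 and the acetal carbon C6.
Remark: compounds 12 to 24 are carried as mixtures of C9 epimers, because both epimers give the same planar C9 radical in step 13.

Step 1
Reactants: 1 5-hydroxyfuran-2(5H)-one; 2 (+)-menthol
Product: 3 (5S)-5-[(1S,2R,5S)-menthyloxy]furan-2(5H)-one
Conditions: camphorsulfonic acid (cat.), toluene, reflux, water separator; crystallisation from petroleum ether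
Reagents that add atoms: none
Why: Acid-catalysed acetalisation of the cyclic hemiacetal, in which the two acetal epimers interconvert under the acid and the (5S) epimer should crystallise, so C6 is fixed by a crystallisation-induced diastereomer transformation.

Step 2
Reactants: 3 (5S)-5-menthyloxyfuran-2(5H)-one; 4 isopropenylmagnesium bromide
Product: 6 (4R,5S)-4-isopropenyl-5-menthyloxydihydrofuran-2(3H)-one (isopropenyl trans to menthyloxy), via silyl ketene acetal 5 (not isolated)
Conditions: CuBr·SMe2 (10 mol %), Me3SiCl, THF, −78 °C; aq. NH4Cl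
Reagents that add atoms: none
Why: Copper-catalysed, chlorosilane-accelerated conjugate addition of a Grignard reagent to a butenolide, in which the menthyloxy group on C6 shields one face so that the isopropenyl group (C10 and C20) enters anti to it and sets C5.

Step 3
Reactants: 6 (4R,5S)-4-isopropenyl-5-menthyloxydihydrofuran-2(3H)-one
Product: 7 (3S,4R,5S)-3-methyl-4-isopropenyl-5-menthyloxydihydrofuran-2(3H)-one (neighbouring substituents trans)
Conditions: LiN(i-Pr)2, THF, −78 °C; MeI
Reagents that add atoms: iodomethane, CI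
Why: Lactone enolate alkylation that brings in C19 anti to the isopropenyl group, at a centre that is planarised again in step 4 so that its configuration here does not matter.

Step 4
Reactants: 7 (3S,4R,5S)-3-methyl-4-isopropenyl-5-menthyloxydihydrofuran-2(3H)-one; 8 4-iodobut-1-ene
Product: 9 (3S,4S,5S)-3-(but-3-enyl)-3-methyl-4-isopropenyl-5-menthyloxydihydrofuran-2(3H)-one (butenyl trans, methyl cis to isopropenyl)
Conditions: LiN(i-Pr)2, THF–DMPU, −78 °C; 8, −78 → −40 °C
Reagents that add atoms: none
Why: Second lactone enolate alkylation, in which the C3–C2–C1 chain again approaches anti to the vicinal isopropenyl group, so that quaternary C4 is formed with C19 cis to C10 and C3 trans to C10, as the trans ring fusion requires.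

Step 5
Reactants: 9 (3S,4S,5S)-3-(but-3-enyl)-3-methyl-4-isopropenyl-5-menthyloxydihydrofuran-2(3H)-one
Product: 10 (3S,3aS,7aS)-3-menthyloxy-4,7a-dimethyl-3a,6,7,7a-tetrahydro-2-benzofuran-1(3H)-one (trans-fused, ring A with C1=C10)
Conditions: second-generation Grubbs catalyst (5 mol %), CH2Cl2, 40 °C
Reagents that add atoms: none
Why: Ring-closing metathesis of a monosubstituted and a 1,1-disubstituted alkene closes ring A as a trisubstituted cyclohexene and touches no stereocentre.

Step 6
Reactants: 10 trans-fused bicyclic acetal lactone; 11 di-tert-butyl fumarate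
Product: 12 di-tert-butyl 2-[(3S,3aS,4R,7aS)-3-menthyloxy-4,7a-dimethyl-1-oxooctahydro-2-benzofuran-4-yl]butanedioate (C19 and C20 cis; C9 epimers)
Conditions: 11 (4 equiv), Fe(acac)3 (30 mol %), PhSiH3 (3 equiv), EtOH, 60 °C
Reagents that add atoms: none
Why: Hydrogen-atom-transfer-initiated Giese addition, in which an iron hydride delivers H to C1 and the tertiary C10 radical adds to the fumarate from the face opposite the axial C19 methyl of the rigid chair, so that C20 ends axial and cis to C19 and C9 ends equatorial.

Step 7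
Reactants: 12 Giese adduct
Product: 15 di-tert-butyl 2-[(1R,2S,3S)-2-(hydroxymethyl)-3-(methoxycarbonyl)-1,3-dimethylcyclohexyl]butanedioate, via potassium formyl carboxylate 13 (not isolated), via potassium hydroxy carboxylate 14 (not isolated)
Conditions: KOH (1.1 equiv), NaBH4, EtOH–H2O, 0 °C → rt; concentrate; MeI, DMF, rt
Reagents that add atoms: potassium hydroxide, [K+].[OH-]; iodomethane, CI
Why: Saponification of the acylal lactone releases the C18 carboxylate, menthol and the C6 aldehyde, borohydride reduces that aldehyde before C5 can epimerise, SN2 alkylation of the carboxylate then gives the methyl ester, and the tert-butyl esters resist hydroxide throughout.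

Step 8
Reactants: 15 hydroxy methyl ester
Product: 16 di-tert-butyl 2-[(1R,2S,3S)-2-formyl-3-(methoxycarbonyl)-1,3-dimethylcyclohexyl]butanedioate
Conditions: Dess–Martin periodinane, CH2Cl2, 0 °C → rt
Reagents that add atoms: none
Why: Dess–Martin oxidation gives the C6 aldehyde without base, so the epimerisable C5 centre between the two quaternary carbons keeps its configuration and the alcohol has no time to lactonise.

Step 9
Reactants: 16 C6 aldehyde; 17 2,3-dibromopropene
Product: 18 di-tert-butyl 2-{(1R,2S,3S)-2-[(1R)-3-bromo-1-hydroxybut-3-enyl]-3-(methoxycarbonyl)-1,3-dimethylcyclohexyl}butanedioate (6R)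
Conditions: indium powder, THF–H2O (1:1), rt, ultrasound
Reagents that add atoms: none
Why: Barbier-type indium-mediated 2-bromoallylation under Felkin–Anh control, in which the allyl reagent attacks anti to C10 (the carbon with the much larger di-tert-butyl succinate arm) and passes H5 and the smaller C4 ester, which should give the 6R carbinol.

Step 10
Reactants: 18 bromoallyl carbinol
Product: 21 2-{(1R,2S,3S)-2-[(1R)-3-bromo-1-(tert-butyldimethylsilyloxy)but-3-enyl]-3-(methoxycarbonyl)-1,3-dimethylcyclohexyl}butanedioic acid, via silyl ether di-tert-butyl ester 19 (not isolated), via bis(trimethylsilyl) ester 20 (not isolated)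
Conditions: TBSOTf, 2,6-lutidine, CH2Cl2, 0 °C; then Me3SiOTf, 0 °C → rt; aq. KH2PO4
Reagents that add atoms: tert-butyldimethylsilyl trifluoromethanesulfonate, CC(C)(C)[Si](C)(C)OS(=O)(=O)C(F)(F)F
Why: Silyl triflate silylation of the hindered C6 alcohol is followed by silyl-triflate-mediated cleavage of both tert-butyl esters with loss of isobutene and by hydrolysis of the silyl esters on work-up, under buffered conditions that leave the methyl ester, the bromoalkene and the silyl ether untouched.

Step 11
Reactants: 21 silyl ether diacid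
Product: 23 2-{(1R,2S,3S)-2-[(1R)-3-bromo-1-(tert-butyldimethylsilyloxy)but-3-enyl]-3-(methoxycarbonyl)-1,3-dimethylcyclohexyl}-4-methoxy-4-oxobutanoic acid (C9 acid, C12 methyl ester), via succinic anhydride 22 (not isolated)
Conditions: DCC, CH2Cl2, 0 °C; then MeOH, DMAP (cat.), rt
Reagents that add atoms: methanol, CO
Why: Carbodiimide dehydration gives the five-membered anhydride, and DMAP-catalysed methanolysis opens it at the unhindered C12 carbonyl rather than at the carbonyl on C9 next to quaternary C10, which leaves the C9 acid free.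

Step 12
Reactants: 23 C9 acid C12 methyl ester
Product: 24 1-(1,3-dioxoisoindolin-2-yl) 4-methyl 2-{(1R,2S,3S)-2-[(1R)-3-bromo-1-(tert-butyldimethylsilyloxy)but-3-enyl]-3-(methoxycarbonyl)-1,3-dimethylcyclohexyl}butanedioate (redox-active ester)
Conditions: N-hydroxyphthalimide, N,N'-diisopropylcarbodiimide, DMAP (cat.), CH2Cl2, rt
Reagents that add atoms: N-hydroxyphthalimide, O=C1c2ccccc2C(=O)N1O
Why: Steglich-type esterification of the only free acid with N-hydroxyphthalimide installs the redox-active ester on C9 and changes no stereocentre that matters.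

Step 13
Reactants: 24 redox-active ester with 2-bromoallyl arm
Product: 25 methyl (1S,4aS,5R,8R,8aS)-8-(tert-butyldimethylsilyloxy)-5-(2-methoxy-2-oxoethyl)-1,4a-dimethyl-6-methylidenedecahydronaphthalene-1-carboxylate (labdane descriptors 4S,5S,6R,9R,10S)
Conditions: NiCl2(dme) (20 mol %), 2,2'-bipyridine (24 mol %), n-Bu4NPF6 (0.1 M), DMF (5 mM in 24), Zn anode, reticulated vitreous carbon cathode, undivided cell, constant current, 2.5 F/mol, rt
Reagents that add atoms: none
Why: Cathodically formed zerovalent nickel inserts into the C8–Br bond, and single-electron transfer to the phthalimide ester breaks the N–O bond and expels CO2 and phthalimide anion, which leaves a secondary C9 radical whichever C9 epimer of 24 was used. The radical is caught by the divalent alkenylnickel on the neighbouring arm, the trivalent seven-membered nickelacycle (Ni, C8, C7, C6, C5, C10, C9) collapses by reductive elimination to the C8–C9 bond, and the zinc anode supplies the two electrons. The closest known reaction type is the intermolecular nickel-electrocatalytic (or zinc-driven) decarboxylative alkenylation of secondary redox-active esters with alkenyl bromides, run here within one molecule. Ring B closes as a six-membered ring at the bromine-bearing alkenyl carbon, a formal 6-exo closure by C(sp3)–C(sp2) reductive elimination and not by radical addition to the double bond, so C17 stays exocyclic. C9 is set at capture and elimination: the two arms are locked trans-diequatorial on the ring A chair, ring B can form only as the second chair of a trans-decalin, and in that chair the CH2CO2Me group should take the equatorial site anti to C5, away from axial H5 and H7, giving 9R. The step needs ring closure to outrun coupling between molecules, hydrogen abstraction and 7-endo attack of the radical on C17, which the proximity of the arms, quaternary C10 and the high dilution secure, and only the C–Br and N–O bonds are reducible at the working potential, so the esters and the silyl ether are spectators.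

Step 14
Reactants: 25 8(17)-methylene decalin diester
Product: 26 methyl (1S,4aS,5R,8R,8aS)-8-(tert-butyldimethylsilyloxy)-1,4a-dimethyl-6-methylidene-5-(2-oxoethyl)decahydronaphthalene-1-carboxylate (C12 aldehyde)
Conditions: i-Bu2AlH (1.05 equiv), CH2Cl2, −78 °C; MeOH, aq. potassium sodium tartrate
Reagents that add atoms: none
Why: Partial ester reduction with a dialkylaluminium hydride at low temperature, in which only the unhindered CH2CO2Me group reacts while the C18 ester on quaternary C4 is shielded, and the aluminium hemiacetal survives until the quench, so the reduction stops at the aldehyde.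

Step 15
Reactants: 26 C12 aldehyde; 27 2-(triphenylphosphoranylidene)propanal
Product: 28 methyl (1S,4aS,5R,8R,8aS)-8-(tert-butyldimethylsilyloxy)-1,4a-dimethyl-6-methylidene-5-[(2E)-3-methyl-4-oxobut-2-enyl]decahydronaphthalene-1-carboxylate (12E enal)
Conditions: toluene, 90 °C
Reagents that add atoms: none
Why: Wittig olefination with a stabilised ylide forms C12=C13 with the E geometry typical of such ylides and brings in C13, C14 and C16.

Step 16
Reactants: 28 12E enal
Product: 29 methyl (1S,4aS,5R,8R,8aS)-8-(tert-butyldimethylsilyloxy)-1,4a-dimethyl-6-methylidene-5-[(2E)-3-methylpenta-2,4-dienyl]decahydronaphthalene-1-carboxylate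
Conditions: Ph3PCH3Br, KOt-Bu, THF, 0 °C; then 28, −78 → 0 °C
Reagents that add atoms: methyltriphenylphosphonium bromide, C[P+](c1ccccc1)(c1ccccc1)c1ccccc1.[Br-]
Why: Wittig methylenation of the enal adds C15 and completes the conjugated diene without touching the 12E bond or the hindered ester.

Step 17
Reactants: 29 triene silyl ether
Product: 30 methyl (1S,4aS,5R,8R,8aS)-8-hydroxy-1,4a-dimethyl-6-methylidene-5-[(2E)-3-methylpenta-2,4-dienyl]decahydronaphthalene-1-carboxylate
Conditions: HF·pyridine, pyridine, THF, 0 °C → rt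
Reagents that add atoms: none
Why: Fluoride-mediated desilylation in a buffered acidic medium frees the equatorial C6 alcohol without forming an alkoxide that could lactonise onto the C18 ester.

Step 18
Reactants: 30 C6 alcohol
Product: 31 methyl (1S,4aS,5R,8R,8aS)-8-acetoxy-1,4a-dimethyl-6-methylidene-5-[(2E)-3-methylpenta-2,4-dienyl]decahydronaphthalene-1-carboxylate (target CNP0212193.1)
Conditions: Ac2O, DMAP, pyridine, rt
Reagents that add atoms: acetic anhydride, CC(=O)OC(C)=O
Why: DMAP-catalysed acetylation of the secondary alcohol proceeds with retention at C6 and gives the target.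

Compound list
1 | 5-hydroxyfuran-2(5H)-one | O=C1C=CC(O)O1 | starting material
2 | (+)-menthol, (1S,2R,5S)-2-isopropyl-5-methylcyclohexan-1-ol | CC(C)[C@H]1CC[C@H](C)C[C@@H]1O | starting material
3 | (5S)-5-[(1S,2R,5S)-menthyloxy]furan-2(5H)-one | O=C1C=C[C@@H](O[C@H]2C[C@@H](C)CC[C@@H]2C(C)C)O1 | intermediate
4 | isopropenylmagnesium bromide | C=C(C)[Mg]Br | starting material
5 | (4R,5S)-4-isopropenyl-5-menthyloxy-2-(trimethylsilyloxy)-4,5-dihydrofuran (silyl ketene acetal, not isolated) | C[Si](C)(C)OC1=C[C@H](C(C)=C)[C@@H](O[C@H]2C[C@@H](C)CC[C@@H]2C(C)C)O1 | intermediate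
6 | (4R,5S)-4-isopropenyl-5-menthyloxydihydrofuran-2(3H)-one | O=C1O[C@H](O[C@H]2C[C@@H](C)CC[C@@H]2C(C)C)[C@@H](C(C)=C)C1 | intermediate
7 | (3S,4R,5S)-3-methyl-4-isopropenyl-5-menthyloxydihydrofuran-2(3H)-one | O=C1O[C@H](O[C@H]2C[C@@H](C)CC[C@@H]2C(C)C)[C@@H](C(C)=C)[C@@H]1C | intermediate
8 | 4-iodobut-1-ene | C=CCCI | starting material
9 | (3S,4S,5S)-3-(but-3-enyl)-3-methyl-4-isopropenyl-5-menthyloxydihydrofuran-2(3H)-one | O=C1O[C@H](O[C@H]2C[C@@H](C)CC[C@@H]2C(C)C)[C@@H](C(C)=C)[C@]1(C)CCC=C | intermediate
10 | (3S,3aS,7aS)-3-menthyloxy-4,7a-dimethyl-3a,6,7,7a-tetrahydro-2-benzofuran-1(3H)-one, trans-fused | O=C1O[C@H](O[C@H]3C[C@@H](C)CC[C@@H]3C(C)C)[C@H]2C(C)=CCC[C@]12C | intermediate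
11 | di-tert-butyl fumarate | CC(C)(C)OC(=O)/C=C/C(=O)OC(C)(C)C | starting material
12 | di-tert-butyl 2-[(3S,3aS,4R,7aS)-3-menthyloxy-4,7a-dimethyl-1-oxooctahydro-2-benzofuran-4-yl]butanedioate, C9 epimers | O=C1O[C@H](O[C@H]3C[C@@H](C)CC[C@@H]3C(C)C)[C@H]2[C@@](C(CC(=O)OC(C)(C)C)C(=O)OC(C)(C)C)(C)CCC[C@]12C | intermediate
13 | potassium salt of the C6-formyl C18-carboxylate (not isolated) | O=C[C@H]2[C@@](C(CC(=O)OC(C)(C)C)C(=O)OC(C)(C)C)(C)CCC[C@]2(C)C(=O)[O-].[K+] | intermediate
14 | potassium salt of the C6-hydroxy C18-carboxylate (not isolated) | OC[C@H]2[C@@](C(CC(=O)OC(C)(C)C)C(=O)OC(C)(C)C)(C)CCC[C@]2(C)C(=O)[O-].[K+] | intermediate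
15 | di-tert-butyl 2-[(1R,2S,3S)-2-(hydroxymethyl)-3-(methoxycarbonyl)-1,3-dimethylcyclohexyl]butanedioate | OC[C@H]2[C@@](C(CC(=O)OC(C)(C)C)C(=O)OC(C)(C)C)(C)CCC[C@]2(C)C(=O)OC | intermediate
16 | di-tert-butyl 2-[(1R,2S,3S)-2-formyl-3-(methoxycarbonyl)-1,3-dimethylcyclohexyl]butanedioate | O=C[C@H]2[C@@](C(CC(=O)OC(C)(C)C)C(=O)OC(C)(C)C)(C)CCC[C@]2(C)C(=O)OC | intermediate
17 | 2,3-dibromopropene | C=C(Br)CBr | starting material
18 | di-tert-butyl 2-{(1R,2S,3S)-2-[(1R)-3-bromo-1-hydroxybut-3-enyl]-3-(methoxycarbonyl)-1,3-dimethylcyclohexyl}butanedioate | C=C(Br)C[C@@H](O)[C@H]2[C@@](C(CC(=O)OC(C)(C)C)C(=O)OC(C)(C)C)(C)CCC[C@]2(C)C(=O)OC | intermediate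
19 | C6 tert-butyldimethylsilyl ether of 18 (not isolated) | C=C(Br)C[C@@H](O[Si](C)(C)C(C)(C)C)[C@H]2[C@@](C(CC(=O)OC(C)(C)C)C(=O)OC(C)(C)C)(C)CCC[C@]2(C)C(=O)OC | intermediate
20 | bis(trimethylsilyl) ester of 21 (not isolated) | C=C(Br)C[C@@H](O[Si](C)(C)C(C)(C)C)[C@H]2[C@@](C(CC(=O)O[Si](C)(C)C)C(=O)O[Si](C)(C)C)(C)CCC[C@]2(C)C(=O)OC | intermediate
21 | 2-{(1R,2S,3S)-2-[(1R)-3-bromo-1-(tert-butyldimethylsilyloxy)but-3-enyl]-3-(methoxycarbonyl)-1,3-dimethylcyclohexyl}butanedioic acid | C=C(Br)C[C@@H](O[Si](C)(C)C(C)(C)C)[C@H]2[C@@](C(CC(=O)O)C(=O)O)(C)CCC[C@]2(C)C(=O)OC | intermediate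
22 | cyclic succinic anhydride of 21 (not isolated) | C=C(Br)C[C@@H](O[Si](C)(C)C(C)(C)C)[C@H]2[C@@](C3CC(=O)OC3=O)(C)CCC[C@]2(C)C(=O)OC | intermediate
23 | C9 acid, C12 methyl ester (4-methoxy-4-oxobutanoic acid carrying the ring A unit at C2) | C=C(Br)C[C@@H](O[Si](C)(C)C(C)(C)C)[C@H]2[C@@](C(CC(=O)OC)C(=O)O)(C)CCC[C@]2(C)C(=O)OC | intermediate
24 | N-hydroxyphthalimide ester of 23 (precursor of the key step) | C=C(Br)C[C@@H](O[Si](C)(C)C(C)(C)C)[C@H]2[C@@](C(CC(=O)OC)C(=O)ON3C(=O)c4ccccc4C3=O)(C)CCC[C@]2(C)C(=O)OC | intermediate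
25 | methyl (1S,4aS,5R,8R,8aS)-8-(tert-butyldimethylsilyloxy)-5-(2-methoxy-2-oxoethyl)-1,4a-dimethyl-6-methylidenedecahydronaphthalene-1-carboxylate (product of the key step) | COC(=O)C[C@@H]1C(=C)C[C@@H](O[Si](C)(C)C(C)(C)C)[C@H]2[C@@]1(C)CCC[C@]2(C)C(=O)OC | intermediate
26 | C12 aldehyde, 5-(2-oxoethyl) analogue of 25 | O=CC[C@@H]1C(=C)C[C@@H](O[Si](C)(C)C(C)(C)C)[C@H]2[C@@]1(C)CCC[C@]2(C)C(=O)OC | intermediate
27 | 2-(triphenylphosphoranylidene)propanal | CC(C=O)=P(c1ccccc1)(c1ccccc1)c1ccccc1 | starting material
28 | 12E enal, 5-[(2E)-3-methyl-4-oxobut-2-enyl] analogue of 25 | O=C/C(C)=C/C[C@@H]1C(=C)C[C@@H](O[Si](C)(C)C(C)(C)C)[C@H]2[C@@]1(C)CCC[C@]2(C)C(=O)OC | intermediate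
29 | triene silyl ether, 5-[(2E)-3-methylpenta-2,4-dienyl] analogue of 25 | C=C/C(C)=C/C[C@@H]1C(=C)C[C@@H](O[Si](C)(C)C(C)(C)C)[C@H]2[C@@]1(C)CCC[C@]2(C)C(=O)OC | intermediate
30 | C6 alcohol, methyl (4S,5S,6R,9R,10S)-6-hydroxylabda-8(17),12E,14-trien-18-oate | C=C/C(C)=C/C[C@@H]1C(=C)C[C@@H](O)[C@H]2[C@@]1(C)CCC[C@]2(C)C(=O)OC | intermediate
31 | methyl (4S,5S,6R,9R,10S)-6-acetoxylabda-8(17),12E,14-trien-18-oate, CNP0212193.1 | C=C/C(C)=C/C[C@@H]1C(=C)C[C@@H](OC(C)=O)[C@H]2[C@@]1(C)CCC[C@]2(C)C(=O)OC | target

Total step count: 18. Longest linear sequence: 18 steps (from 1 and 2 to 31). All other building blocks are bought.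

Steps most likely to fail

Step 13. Capture of the C9 radical by nickel may be slow, so that hydrogen abstraction, reductive loss of bromine or coupling between molecules takes over. Facial control at C9 may also be weak, and C9 cannot be corrected afterwards.

The fallback keeps the C8–C9 disconnection and the carboxyl-derived radical but replaces the cross-coupling by a nickel-free reductive radical cyclisation onto an alkyne. It sets out from 16 and comes back at 25.
- Indium and propargyl bromide in aqueous THF should add to the C6 aldehyde under the same Felkin–Anh control to give the homopropargylic alcohol F1.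
- The operations of steps 10, 11 and 12 would then give the silyl ether diacid F2, the C9 acid C12 methyl ester F3 and the N-hydroxyphthalimide ester F4.
- Blue-light irradiation of F4 with Ru(bpy)3(PF6)2, Hantzsch ester and i-Pr2NEt in CH2Cl2 releases the same C9 radical. It adds 6-exo-dig to C8 through a chair-like transition state, and the C17 vinyl radical takes a hydrogen atom from the Hantzsch ester to give 25.

Step 9. Addition to the aldehyde between two quaternary carbons may be sluggish. The two carbonyl faces may be poorly distinguished, and the new alkoxide may lactonise onto the C18 ester.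

The fallback replaces substrate control by reagent control through an oxidation–reduction pair. It sets out from 18 (as a mixture of C6 epimers) and comes back at 18 (6R).
- Dess–Martin oxidation gives the beta,gamma-unsaturated bromoallyl ketone F5.
- Corey–Bakshi–Shibata reduction with the (S)-methyl oxazaborolidine and catecholborane at −78 °C treats ring carbon C5 as the large group and C7H2 as the small group, and should deliver the 6R alcohol.

Step 6. Addition of the crowded tertiary C10 radical to the fumarate may be slower than its quenching by the hydride and silane system, and the iron hydride may consume the fumarate.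

The fallback separates radical generation from hydride chemistry. It sets out from 10 and comes back at 12.
- Mukaiyama hydration (Mn(dpm)3, PhSiH3, O2, i-PrOH) gives the tertiary C10 alcohol F6.
- Acylation with methyl chlorooxoacetate (Et3N, DMAP) gives the methyl oxalate F7.
- One equivalent of aqueous CsOH gives the cesium oxalate F8.
- Visible-light photoredox coupling of F8 with 11 (Ir[dF(CF3)ppy]2(dtbbpy)PF6, DME–DMF, water) expels two molecules of CO2 and forms the same C10 radical with no hydrogen-atom donor present. The facial bias from the axial C19 methyl is unchanged.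

Further compounds
F1 | step 13 | di-tert-butyl 2-{(1R,2S,3S)-2-[(1R)-1-hydroxybut-3-ynyl]-3-(methoxycarbonyl)-1,3-dimethylcyclohexyl}butanedioate | C#CC[C@@H](O)[C@H]2[C@@](C(CC(=O)OC(C)(C)C)C(=O)OC(C)(C)C)(C)CCC[C@]2(C)C(=O)OC
F2 | step 13 | 2-{(1R,2S,3S)-2-[(1R)-1-(tert-butyldimethylsilyloxy)but-3-ynyl]-3-(methoxycarbonyl)-1,3-dimethylcyclohexyl}butanedioic acid | C#CC[C@@H](O[Si](C)(C)C(C)(C)C)[C@H]2[C@@](C(CC(=O)O)C(=O)O)(C)CCC[C@]2(C)C(=O)OC
F3 | step 13 | alkyne analogue of 23 (C9 acid, C12 methyl ester) | C#CC[C@@H](O[Si](C)(C)C(C)(C)C)[C@H]2[C@@](C(CC(=O)OC)C(=O)O)(C)CCC[C@]2(C)C(=O)OC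
F4 | step 13 | alkyne analogue of 24 (N-hydroxyphthalimide ester) | C#CC[C@@H](O[Si](C)(C)C(C)(C)C)[C@H]2[C@@](C(CC(=O)OC)C(=O)ON3C(=O)c4ccccc4C3=O)(C)CCC[C@]2(C)C(=O)OC
F5 | step 9 | di-tert-butyl 2-[(1R,2S,3S)-2-(3-bromobut-3-enoyl)-3-(methoxycarbonyl)-1,3-dimethylcyclohexyl]butanedioate (C6 ketone) | C=C(Br)CC(=O)[C@H]2[C@@](C(CC(=O)OC(C)(C)C)C(=O)OC(C)(C)C)(C)CCC[C@]2(C)C(=O)OC
F6 | step 6 | C10 tertiary alcohol from 10 (4-hydroxy-3-menthyloxy-4,7a-dimethyloctahydro-2-benzofuran-1-one, C10 epimers) | O=C1O[C@H](O[C@H]3C[C@@H](C)CC[C@@H]3C(C)C)[C@H]2C(C)(O)CCC[C@]12C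
F7 | step 6 | methyl oxalate of F6 | O=C1O[C@H](O[C@H]3C[C@@H](C)CC[C@@H]3C(C)C)[C@H]2C(C)(OC(=O)C(=O)OC)CCC[C@]12C
F8 | step 6 | cesium oxalate of F6 | O=C1O[C@H](O[C@H]3C[C@@H](C)CC[C@@H]3C(C)C)[C@H]2C(C)(OC(=O)C(=O)[O-])CCC[C@]12C.[Cs+]
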